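## Retrosynthetic overview
1. The geranyl ether C–O bond is cut last, by a Mitsunobu reaction with geraniol, which leads back to diacyl triol 6.
2. The aryl–C(=O) bond of the 2-methylbutanoyl group comes from an O→C acyl shift (Fries) of aryl ester 5, whose ring has only one free carbon.
3. The ester C–O bond and the only stereocentre are made together in a carbene-catalysed redox esterification of achiral tiglaldehyde 2 with phenol 1, with enantioselective protonation.
4. No ring is formed. The benzene ring with its methyl, acetyl and three oxygens is bought as 1.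

Assumption: 1 (3-methylphloracetophenone) is taken as a catalogue chemical, and the SMILES is read as the (2R)-2-methylbutanoyl, (2E)-geranyl compound.

## Route

Step 1
Reactants: 1 1-(2,4,6-trihydroxy-3-methylphenyl)ethan-1-one; 2 (2E)-2-methylbut-2-enal (tiglaldehyde)
Product: 5 4-acetyl-3,5-dihydroxy-2-methylphenyl (2R)-2-methylbutanoate, via azolium enolate 3 (not isolated), via acyl azolium 4 (not isolated)
Conditions: N-mesityl cis-aminoindanol-derived triazolium chloride (10 mol %, enantiomer giving the (2R) product), i-Pr2NEt (20 mol %), THF–PhMe 1:2, 40 °C, 2 (1.3 equiv) added over 6 h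
Reagents that add atoms: none
Why: Proposed new method: the free carbene adds to the CHO of 2 and the phenol protonates C3 of the extended (s-trans) dienol, so enolate 3 forms as one geometric isomer (ethyl cis to O, methyl cis to the azolium) because at that point the catalyst distinguishes a methyl from a propenyl arm rather than a methyl from an ethyl group; the indane wall of the appropriate catalyst enantiomer then leaves only the Si face of Cα open to the ArOH proton, giving (R)-4, and the unchelated, most nucleophilic 4-OH of 1 takes the acyl group faster than 4 can re-enolise; the closest known reaction types are the NHC internal redox esterification of enals and the NHC-catalysed enantioselective protonation of azolium enolates made from α,α-dihalo aldehydes or aryl alkyl ketenes in the presence of phenols, neither of which has been shown for an α,α-dialkyl (Me/Et) enolate.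

Step 2
Reactants: 5 4-acetyl-3,5-dihydroxy-2-methylphenyl (2R)-2-methylbutanoate
Product: 6 (2R)-1-(3-acetyl-2,4,6-trihydroxy-5-methylphenyl)-2-methylbutan-1-one
Conditions: AlCl3 (4 equiv), CH2Cl2–PhNO2 4:1, 0 → 40 °C; then 1 M HCl, 0 °C
Reagents that add atoms: none
Why: Fries rearrangement, in which AlCl3 ionises the aryl ester and the acylium ion re-enters at the only unsubstituted ring carbon (flanked by two O donors), so any minor O-regioisomer of 5 also converges on 6, and the α-stereocentre is untouched because neither the acylium ion nor the chelated, doubly ortho-substituted ketone enolises without base at ≤40 °C, as in the known AlCl3 acylations of phloroglucinols with enantiopure 2-methylbutanoyl chloride.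

Step 3
Reactants: 6 (2R)-1-(3-acetyl-2,4,6-trihydroxy-5-methylphenyl)-2-methylbutan-1-one; 7 geraniol, (2E)-3,7-dimethylocta-2,6-dien-1-ol
Product: 9 (2R)-1-[3-acetyl-4-{[(2E)-3,7-dimethylocta-2,6-dien-1-yl]oxy}-2,6-dihydroxy-5-methylphenyl]-2-methylbutan-1-one, via geranyloxyphosphonium ion 8 (not isolated)
Conditions: 7 (1.05 equiv), PPh3, DIAD (1.15 equiv each), THF, 0 °C → rt
Reagents that add atoms: none
Why: Mitsunobu etherification (SN2 at C1 of 8, so the 2E alkene is kept and no base reaches the stereocentre), in which the 2-OH between the two carbonyls is doubly chelated and inert, the 4-OH beside the small acetyl group should be favoured (selectivity modest and unproven) over the 6-OH beside the α-branched ketone, whose sec-butyl arm shields it when its carbonyl chelates the central OH, and the neutral conditions suppress dearomatising C-alkylation of the fully substituted ring.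

## Compound list
1 | 1-(2,4,6-trihydroxy-3-methylphenyl)ethan-1-one (3-methylphloracetophenone) | CC(=O)c1c(O)cc(O)c(C)c1O | starting material
2 | (2E)-2-methylbut-2-enal (tiglaldehyde) | C/C=C(\C)C=O | starting material
3 | (Z)-azolium enolate: 1-[cis-2-mesityl-5a,10b-dihydro-4H,6H-indeno[2,1-b][1,2,4]triazolo[4,3-d][1,4]oxazin-2-ium-1-yl]-2-methylbut-1-en-1-olate, ethyl cis to O (the structures of 3 and 4 do not show the hand of the catalyst) | Cc1cc(C)c(c(C)c1)[n+]1c(/C([O-])=C(\C)CC)n2c(n1)COC1Cc3ccccc3C12 | intermediate (not isolated)
4 | acyl azolium: cis-2-mesityl-1-[(2R)-2-methylbutanoyl]-5a,10b-dihydro-4H,6H-indeno[2,1-b][1,2,4]triazolo[4,3-d][1,4]oxazin-2-ium | Cc1cc(C)c(c(C)c1)[n+]1c(C(=O)[C@H](C)CC)n2c(n1)COC1Cc3ccccc3C12 | intermediate (not isolated)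
5 | 4-acetyl-3,5-dihydroxy-2-methylphenyl (2R)-2-methylbutanoate | CC[C@@H](C)C(=O)Oc1cc(O)c(C(C)=O)c(O)c1C | intermediate
6 | (2R)-1-(3-acetyl-2,4,6-trihydroxy-5-methylphenyl)-2-methylbutan-1-one | CC[C@@H](C)C(=O)c1c(O)c(C)c(O)c(C(C)=O)c1O | intermediate
7 | geraniol, (2E)-3,7-dimethylocta-2,6-dien-1-ol | OC/C=C(\C)CCC=C(C)C | starting material
8 | [(2E)-3,7-dimethylocta-2,6-dien-1-yl]oxy(triphenyl)phosphonium | CC(C)=CCC/C(C)=C/CO[P+](c1ccccc1)(c1ccccc1)c1ccccc1 | intermediate (not isolated)
9 | (2R)-1-[3-acetyl-4-{[(2E)-3,7-dimethylocta-2,6-dien-1-yl]oxy}-2,6-dihydroxy-5-methylphenyl]-2-methylbutan-1-one (CNP0106233.1) | CC[C@@H](C)C(=O)c1c(O)c(C)c(OC/C=C(\C)CCC=C(C)C)c(C(C)=O)c1O | target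

Total step count: 3. Longest linear sequence: 3.

## Steps most likely to fail

**Step 1 (the proposed new step).**
- The ee will be low if enolate 3 forms as an E/Z mixture or re-enolises.
- The α-branched enal may turn over slowly.
- Amine-promoted chromene formation between 1 and 2 may compete.
- The sense of induction must be checked on the first run by chiral HPLC of 5; both catalyst antipodes are equally available.

The fallback uses known chemistry, sets out from 2 and comes back at 5. Pinnick oxidation of 2 (NaClO2, NaH2PO4, 2-methylbut-2-ene, t-BuOH–H2O) gives tiglic acid F1, which can also be bought. Hydrogenation over Ru(OAc)2[(R)-H8-BINAP] (H2 2–4 atm, MeOH) gives (R)-2-methylbutanoic acid F2, at the mid-90s % ee known for this substrate–catalyst pair. Steglich esterification of F2 with the free 4-OH of 1 (DCC, cat. DMAP, CH2Cl2–THF, 0 °C) gives 5.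

**Step 3.**
- The two outer OH groups of 6 differ only in their neighbour (acetyl versus sec-butyl ketone), so the 4-O/6-O ratio may be modest.
- The product must be confirmed by an NOE from OCH2 to the acetyl CH3.

The fallback attaches the geranyl group before the second acyl group, when the regiochemistry is unambiguous. It sets out from 5 and comes back at 9.
- Compound 5 is taken through acid F2 and chloride F3 to triol ketone F5, exactly as in the fallback for step 2.
- A Mitsunobu reaction of F5 with 7 hits the only unchelated OH (para to the ketone). It gives (2R)-1-[4-(geranyloxy)-2,6-dihydroxy-3-methylphenyl]-2-methylbutan-1-one F6.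
- Magnesium-mediated ortho-formylation (MgCl2, Et3N, paraformaldehyde, THF, reflux) tolerates the allylic ether and fills the last ring carbon. It gives 2-(geranyloxy)-4,6-dihydroxy-3-methyl-5-[(2R)-2-methylbutanoyl]benzaldehyde F7. The ee is rechecked here because MgCl2/Et3N can enolise ketones.
- MeMgBr (4 equiv, THF, −40 → 0 °C) adds only to the aldehyde, because the ketone is a hindered, chelated bis-phenoxide. It gives (2R)-1-[4-(geranyloxy)-2,6-dihydroxy-3-(1-hydroxyethyl)-5-methylphenyl]-2-methylbutan-1-one F8, as an epimer mixture at the transient carbinol carbon.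
- MnO2 (CH2Cl2, rt) oxidises F8 to 9.

**Step 2.**
- Partial racemisation may occur through an acylium/ketene or an aluminium enolate.
- Attack on a ring that already carries an acetyl group may be slow.
- The ester may cleave back to 1.

The ee is rechecked at 6, and recrystallisation of 6 would be tried to upgrade it if needed. The fallback reverses the order of the two acyl groups, sets out from 5 and comes back at 6.
- LiOH/H2O2 (THF–H2O, 0 °C) cleaves 5 to acid F2 and recovered 1.
- Oxalyl chloride with cat. DMF (CH2Cl2, 0 °C) gives (R)-2-methylbutanoyl chloride F3.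
- Friedel–Crafts acylation of the much more nucleophilic 2-methylphloroglucinol F4 (bought; AlCl3, CH2Cl2–PhNO2, 0 °C → rt; its two free ring positions are equivalent) gives (2R)-1-(2,4,6-trihydroxy-3-methylphenyl)-2-methylbutan-1-one F5.
- The well-established C-acetylation of a monoacylphloroglucinol at the last free ring carbon (Ac2O, BF3·OEt2, 50–60 °C, then aqueous work-up) gives 6.

## Further compounds
F1 | step 1 | tiglic acid, (2E)-2-methylbut-2-enoic acid | C/C=C(\C)C(=O)O
F2 | step 1 | (R)-2-methylbutanoic acid | CC[C@@H](C)C(=O)O
F3 | step 2 | (R)-2-methylbutanoyl chloride | CC[C@@H](C)C(=O)Cl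
F4 | step 2 | 2-methylphloroglucinol, 2-methylbenzene-1,3,5-triol (bought) | Cc1c(O)cc(O)cc1O
F5 | step 2 | (2R)-1-(2,4,6-trihydroxy-3-methylphenyl)-2-methylbutan-1-one | CC[C@@H](C)C(=O)c1c(O)cc(O)c(C)c1O
F6 | step 3 | (2R)-1-[4-{[(2E)-3,7-dimethylocta-2,6-dien-1-yl]oxy}-2,6-dihydroxy-3-methylphenyl]-2-methylbutan-1-one | CC[C@@H](C)C(=O)c1c(O)cc(OC/C=C(\C)CCC=C(C)C)c(C)c1O
F7 | step 3 | 2-{[(2E)-3,7-dimethylocta-2,6-dien-1-yl]oxy}-4,6-dihydroxy-3-methyl-5-[(2R)-2-methylbutanoyl]benzaldehyde | CC[C@@H](C)C(=O)c1c(O)c(C=O)c(OC/C=C(\C)CCC=C(C)C)c(C)c1O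
F8 | step 3 | (2R)-1-[4-{[(2E)-3,7-dimethylocta-2,6-dien-1-yl]oxy}-2,6-dihydroxy-3-(1-hydroxyethyl)-5-methylphenyl]-2-methylbutan-1-one (carbinol epimers) | CC[C@@H](C)C(=O)c1c(O)c(C(C)O)c(OC/C=C(\C)CCC=C(C)C)c(C)c1O
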